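Numbering used throughout: lactone ring O1, C2 (C=O), C3=C4, C5 (OH), C6; side chain C7 (OH) and C8 (Ph). Flavanone atoms are primed: O1′, C2′ (Ph), C3′, C4′ (C=O), C4a′, C5′ (OH), C6′ (bears C8), C7′ (OH), C8′, C8a′. Ring A is the benzo ring and ring C the pyranone ring of the flavanone.

## Analysis of the target

The target is a (2′S)-5′,7′-dihydroxyflavanone whose ring A carbon C6′ carries C8 of a two-carbon chain, C8(H)(Ph)–C7(H)(OH), which ends at C6 of a 5-hydroxy-5,6-dihydro-2H-pyran-2-one. There are five stereocentres: C5 (S), C6 (R), C7 (R) and C8 (S) are contiguous, and C2′ (S) is remote and independent of them. On the lactone ring the C5 hydroxyl is cis to the C6 side chain. Along the chain C6–O1 and C7–OH are syn, and C7–O and C8–Ph are trans when C6 is tied to an ortho oxygen of ring A in a six-membered ring. The sensitive groups are: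
- the conjugated lactone (hydrogenation, conjugate addition of the free C7 hydroxyl under base, translactonisation through the C5 hydroxyl);
- the flavanone (base opens ring C and racemises C2′);
- the phloroglucinol-type ring A (halogenating and strongly oxidising reagents);
- the doubly benzylic C8–H.

The hard points are C8, a diarylmethine stereocentre flanked by two ortho oxygens and adjacent to a carbinol, and the regiochemistry of ring C, whose oxygen O1′ must be the ring A oxygen para to C6′. The strategy rests on one feature: C8 is benzylic to ring A and ortho to a phenolic oxygen (C7′–O, equivalent to C5′–O until ring C exists). C8 can therefore be the electrophilic carbon of an ortho-quinone methide, C7 the nucleophilic carbon of an α-oxygenated enolate, and C6 the acyl carbon that the ortho oxygen captures as a lactone.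

## Retrosynthetic reasoning

Deprotection (26 from 25). No skeletal bond is cut. The C7 oxygen carries a benzyl ether and the C5, C5′ and C7′ oxygens carry methoxymethyl acetals. One boron Lewis acid at low temperature removes all four without base and without hydrogen, the two conditions the conjugated lactone of 26 does not tolerate.

Ring C (25 from 23, and 23 back to 20). The C4′–C4a′ bond is cut. The C4′ ketone cannot be present while 14 or a hydride reagent is in use, and the acidic acylation that makes it cannot be run while the furan is present, so ring C is closed after the lactone is complete. Cutting C4′–C4a′ and not O1′–C2′ leaves an aryl ether whose oxygen is already O1′ and whose C2′ centre already exists. The closure therefore cannot give the 8-substituted isomer and does not touch C2′. Because C5′–O and C7′–O carry the same group, the two positions ortho to the ether oxygen are equivalent. The acid 23 goes back through aldehyde 22 and diol 21 to the terminal alkene of 20, a carboxyl equivalent that is inert to every earlier step.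

Lactone (20 back to 16). The C5 acetal is removed (19), and the C5 carbinol is traced to the ketone of 18, where hydride should enter opposite the C6 substituent. Dione 18 comes from lactol 17, and 17 from furyl carbinol 16 by oxidative ring expansion. In that step the carbinol oxygen becomes O1 and the four furan carbons become C2–C5. No C–C bond has to be made stereoselectively for C5; it follows from C6.

C5–C6 bond and C6 (16 back to 10). Carbinol 16 comes from ketone 15, so that C6 is set by a chiral reduction catalyst with the Felkin–Anh preference of the α-benzyloxy ketone pointing the same way. Ketone 15 comes from amide 12 and 2-furyllithium 14 (from furan 13). Amide 12 comes from 11, and 11 from lactone 10 by opening with an amine, which keeps C6 at the acyl level for exactly one addition.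

Key disconnection (10 to 9 and 8). C7–C8 and the aryl O–C6 ester bond are cut together. This is the only place where both benzylic stereocentres can be made in one operation from achiral or racemic partners. The forward reaction has to add a chiral, catalyst-bound enolate derived from 8 to the exocyclic carbon of 9 with face control and then lactonise on the phenoxide.

Quinone methide precursor (9, 7, 6 back to 4 and 5). Quinone methide 9 is released from sulfone 7 by base. Sulfone 7 comes from benzhydrol 6 by exchange of the hydroxyl for sulfinate, and 6 from salicylaldehyde 4 and 5. The stereocentre of 6 and 7 is irrelevant because it is erased in 9.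

Ring A oxygens and C2′ (4 and 3 back to 1 and 2). Two identical acetals on the C5′ and C8a′ oxygens would make the simplest precursor. After the lactone is opened and the third oxygen protected, however, ring A would carry three indistinguishable oxygens, and ring C could then close on the wrong one. The oxygen para to the formyl group of 1 is therefore used at the outset to carry the whole O1′–C2′(Ph)–C3′–C4′ unit as the (S)-1-phenylbut-3-enyl ether. It is installed from 2 with inversion, and one acetal then goes on one of the two equivalent ortho hydroxyls (4). This differentiates the oxygens, sets C2′ and places the ring C carbons in two steps.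

## Alternatives that were turned down

Alternative 1: The disconnection is C4′–C4a′ alone, made last. In the forward direction the (S)-3-aryloxy-3-phenylpropanoic acid A1, which already carries the complete bis-silylated hydroxy lactone, is activated with (CF3CO)2O and acylates ring A ortho to the ether oxygen to give the fully protected target A2.
- For: the regiochemistry is fixed by symmetry, C2′ comes from a chiral alcohol, and the ketone appears after all organometallic steps.
- Against, as an organising idea: it does not address the difficult part of the molecule. A1 already contains C5–C8 and the C8–C6′ bond, and the plan does not say how they are made.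
- Comparison: on ring C it is as strong as anything available, and the chosen route uses the same type of closure as step 16 (23 to 25). The chosen strategy adds the bond construction that this one presupposes: C7–C8 with both stereocentres, and C6 delivered at the acyl level.

Alternative 2: The disconnection is the C5–O bond with transposition of the alkene. The β,γ-unsaturated lactone A3 (3,6-dihydro-2H-pyran-2-one with free C7 hydroxyl) is epoxidised with VO(acac)2 and t-BuOOH on the face of the side chain to give epoxy lactone A4. Base then opens A4 by E1cB to the 5-hydroxy enone A5.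
- For: C5 is set from C7 by hydroxyl direction, no furan is needed, and the lactone requires two operations where the chosen route uses three.
- Against:
  - A3 is a skipped enoate with acidic C3 protons and should slip into conjugation before it is epoxidised.
  - The directing hydroxyl is homoallylic and on a freely rotating exocyclic carbon, so the face preference is not secure.
  - The E1cB step needs base on a compound that already contains the flavanone (ring C opening, loss of C2′).
  - That step produces the enone next to a free C7 hydroxyl, which can add to C4.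
  - The plan is silent on C7–C8.
- Comparison: it is stronger on step count at the lactone. The chosen route offers instead a C5 centre set by hydride approach opposite the C6 substituent on a nearly flat ring, and it keeps base and oxidants away from the flavanone by forming it later.

Alternative 3: The disconnection is C4a′–C5′, with ring A built last. The bicyclic 2-pyranone A6, itself to be derived from triacetic acid lactone A7, is opened at its lactone carbonyl by Mg(OMe)2 in methanol. The side-chain methylene carbanion then acylates the resulting ester to give the cinnamoyl phloroglucinol (chalcone) A8.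
- For: the three ring A oxygens are differentiated by construction, the building block is cheap, and C7 and C8 could be set on a non-aromatic precursor.
- Against:
  - Both hydroxyls flanking the cinnamoyl ketone of A8 (C5′ and C8a′) are free, so ring C can close either way.
  - The oxa-Michael closure is not controlled at C2′ and is reversible under base.
  - The open triketone can also condense in the aldol sense.
  - A6 needs its own multi-step synthesis.
  - The lactone end still has to be elaborated after a base-labile flavanone is in place.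
- Comparison: it is stronger on oxygen differentiation, which the chosen route handles with one selective etherification. It is weaker on every stereochemical question, which the chosen route answers with one catalytic step for C7 and C8 and one inversion for C2′.

Key step: step 5

Assumption (chemistry): quinone methide 9 is taken to react as its E isomer and O-benzoylquinidine is taken to be the pseudoenantiomer that delivers the 4S configuration of 10; if the first run shows the opposite sense, O-benzoylquinine is used with no other change.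

In the names below, Ar = 2,6-bis(methoxymethoxy)-4-{[(1S)-1-phenylbut-3-en-1-yl]oxy}phenyl.

## Steps

Step 1
Reactants: 1 2,4,6-trihydroxybenzaldehyde; 2 (1R)-1-phenylbut-3-en-1-ol
Product: 3 2,6-dihydroxy-4-{[(1S)-1-phenylbut-3-en-1-yl]oxy}benzaldehyde
Conditions: PPh3, DIAD, THF, 0 °C → rt
Reagents that add atoms: none
Why: Mitsunobu etherification; the C4 hydroxyl of 1 is the most acidic and is not held in a hydrogen bond to the formyl group, so it should react first. The carbinol centre of 2 is inverted (SN2 on the alkoxyphosphonium ion), which sets C2′ as S.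

Step 2
Reactants: 3 2,6-dihydroxy-4-{[(1S)-1-phenylbut-3-en-1-yl]oxy}benzaldehyde
Product: 4 2-hydroxy-6-(methoxymethoxy)-4-{[(1S)-1-phenylbut-3-en-1-yl]oxy}benzaldehyde
Conditions: MOMCl (1.05 equiv), i-Pr2NEt, CH2Cl2, 0 °C
Reagents that add atoms: chloromethyl methyl ether, COCCl
Why: Acetal formation on one of two equivalent phenols; after the first acetal is in place the remaining hydroxyl is locked in a hydrogen bond to the aldehyde and is far less nucleophilic, so the reaction should stop at the mono-ether.

Step 3
Reactants: 4 2-hydroxy-6-(methoxymethoxy)-4-{[(1S)-1-phenylbut-3-en-1-yl]oxy}benzaldehyde; 5 phenylmagnesium bromide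
Product: 6 2-[hydroxy(phenyl)methyl]-3-(methoxymethoxy)-5-{[(1S)-1-phenylbut-3-en-1-yl]oxy}phenol (both carbinol epimers)
Conditions: THF, −20 → 0 °C; aq NH4Cl
Reagents that add atoms: none
Why: Grignard addition to the aldehyde; the first equivalent of 5 deprotonates the phenol and the second adds. The new carbinol centre is of no consequence because it is erased in step 5.

Step 4
Reactants: 6 2-[hydroxy(phenyl)methyl]-3-(methoxymethoxy)-5-{[(1S)-1-phenylbut-3-en-1-yl]oxy}phenol
Product: 7 3-(methoxymethoxy)-2-[(4-methylbenzenesulfonyl)(phenyl)methyl]-5-{[(1S)-1-phenylbut-3-en-1-yl]oxy}phenol (both epimers at the sulfonyl-bearing carbon)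
Conditions: TolSO2Na, AcOH, CH2Cl2, rt
Reagents that add atoms: sodium p-toluenesulfinate, [Na+].[O-]S(=O)c1ccc(C)cc1
Why: SN1-type substitution; the ortho-hydroxy benzhydrol ionises under weak acid and the sulfinate is captured at sulfur to give a stable, storable sulfone. Acetic acid is too weak to cleave the acetal or the benzylic aryl ether.

Step 5
Reactants: 7 3-(methoxymethoxy)-2-[(4-methylbenzenesulfonyl)(phenyl)methyl]-5-{[(1S)-1-phenylbut-3-en-1-yl]oxy}phenol; 8 (benzyloxy)acetyl chloride
Product: 10 (3R,4S)-3-(benzyloxy)-5-(methoxymethoxy)-4-phenyl-7-{[(1S)-1-phenylbut-3-en-1-yl]oxy}-3,4-dihydro-2H-chromen-2-one, via ortho-quinone methide 9 (not isolated)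
Conditions: Cs2CO3, CH2Cl2, rt, filtration; then O-benzoylquinidine (10 mol %), i-Pr2NEt, slow addition of 8, CH2Cl2, −78 → −30 °C; DBU (0.1 equiv), rt
Reagents that add atoms: none
Why: Base removes sulfinate from 7 to give quinone methide 9, which is freed from the sulfinate salt before 8 is introduced so that neither sulfinate nor a free phenoxide competes for the acylating agent. Acid chloride 8 and i-Pr2NEt give the (Z)-α-benzyloxy ammonium enolate on the quinuclidine nitrogen of the catalyst; its open face adds to the exocyclic carbon of 9 (Michael step, C7–C8), a step driven by the return of ring A to the aromatic state and therefore tolerant of the two donor oxygens on 9. The phenoxide so formed attacks the acylammonium carbon in a 6-exo-trig closure, which forms the aryl ester bond O–C6, closes the dihydrocoumarin ring and releases the catalyst. The closest known reaction type is the Lewis-base-catalysed formal [4+2] annulation of ortho-quinone methides with ketene-derived ammonium enolates to 3,4-dihydrocoumarins; only the α-alkoxy group on the enolate is an extension. C8 (C4 of 10) is set by the catalyst, which fixes the enolate face and, through the compact transition state, the face of 9; the stereocentre of 7 is erased in 9 and the remote ether centre is not expected to interfere. C7 (C3 of 10) is set kinetically by the same catalyst and thermodynamically by base: the peri methoxymethoxy group forces the C4 phenyl pseudo-axial, so the trans-diaxial isomer should be favoured and catalytic DBU converts any cis isomer into it without touching C8. The step needs chemoselectivity for the catalysed C–C bond formation over ketene dimerisation and uncatalysed cycloaddition, which slow addition of 8 at low temperature to preformed 9 secures, and a single reacting geometry of 9 for face selectivity at C8.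

Step 6
Reactants: 10 (3R,4S)-3-(benzyloxy)-5-(methoxymethoxy)-4-phenyl-7-{[(1S)-1-phenylbut-3-en-1-yl]oxy}-3,4-dihydro-2H-chromen-2-one
Product: 11 (2R,3S)-2-(benzyloxy)-3-[2-hydroxy-6-(methoxymethoxy)-4-{[(1S)-1-phenylbut-3-en-1-yl]oxy}phenyl]-N-methoxy-N-methyl-3-phenylpropanamide
Conditions: MeNH(OMe)·HCl, AlMe3, CH2Cl2, 0 °C → rt
Reagents that add atoms: N,O-dimethylhydroxylamine hydrochloride, CNOC.Cl
Why: Aminolysis of the aryl ester by the aluminium amide (Weinreb amide formation) opens the lactone without enolising C7 and releases the ortho phenol. C6 stays at the acyl level, ready for a single carbon nucleophile.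

Step 7
Reactants: 11 (2R,3S)-2-(benzyloxy)-3-[2-hydroxy-6-(methoxymethoxy)-4-{[(1S)-1-phenylbut-3-en-1-yl]oxy}phenyl]-N-methoxy-N-methyl-3-phenylpropanamide
Product: 12 (2R,3S)-3-Ar-2-(benzyloxy)-N-methoxy-N-methyl-3-phenylpropanamide
Conditions: MOMCl, i-Pr2NEt, n-Bu4NI (cat.), CH2Cl2, 40 °C
Reagents that add atoms: chloromethyl methyl ether, COCCl
Why: Acetal protection of the hindered phenol; with both ortho oxygens now carrying the same group, the two free positions of ring A become equivalent, which removes any regiochemical question in step 16.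

Step 8
Reactants: 12 (2R,3S)-3-Ar-2-(benzyloxy)-N-methoxy-N-methyl-3-phenylpropanamide; 13 furan
Product: 15 (2R,3S)-3-Ar-2-(benzyloxy)-1-(furan-2-yl)-3-phenylpropan-1-one, via 2-furyllithium 14 (not isolated)
Conditions: 13, n-BuLi, THF, −78 → 0 °C; then 12, −78 °C; aq NH4Cl
Reagents that add atoms: none
Why: Organolithium addition to a Weinreb amide stops at the ketone because the chelated tetrahedral intermediate survives until work-up. The step forms C5–C6 and brings in C2–C5 of the lactone as the furan.

Step 9
Reactants: 15 (2R,3S)-3-Ar-2-(benzyloxy)-1-(furan-2-yl)-3-phenylpropan-1-one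
Product: 16 (1S,2R,3S)-3-Ar-2-(benzyloxy)-1-(furan-2-yl)-3-phenylpropan-1-ol
Conditions: RuCl[(S,S)-TsDPEN](p-cymene) (2 mol %), HCO2H/Et3N (5:2), CH2Cl2, rt
Reagents that add atoms: none
Why: Noyori asymmetric transfer hydrogenation of a 2-acylfuran; the (S,S) catalyst should deliver hydride to the face that gives the 1S carbinol, which is the C6 configuration of the target (R there only because the priorities change). The Felkin–Anh preference of the α-benzyloxy ketone (C–O bond anti to the incoming hydride) leads to the same 6,7-syn product, so catalyst and substrate should reinforce each other.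

Step 10
Reactants: 16 (1S,2R,3S)-3-Ar-2-(benzyloxy)-1-(furan-2-yl)-3-phenylpropan-1-ol
Product: 17 (2S)-2-[(1R,2S)-2-Ar-1-(benzyloxy)-2-phenylethyl]-6-hydroxy-2H-pyran-3(6H)-one (both C6 epimers)
Conditions: VO(acac)2 (5 mol %), t-BuOOH, CH2Cl2, 0 °C → rt
Reagents that add atoms: tert-butyl hydroperoxide, CC(C)(C)OO
Why: Achmatowicz rearrangement; the vanadium alkoxide of the furyl carbinol transfers peroxide oxygen to the neighbouring furan and the ene-dione recloses through the C6 hydroxyl, which becomes O1. This hydroxyl-directed oxidant is chosen because a halogen electrophile would attack the trialkoxy ring A, while the isolated terminal alkene is inert to it; C6 is not touched.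

Step 11
Reactants: 17 (2S)-2-[(1R,2S)-2-Ar-1-(benzyloxy)-2-phenylethyl]-6-hydroxy-2H-pyran-3(6H)-one
Product: 18 (6S)-6-[(1R,2S)-2-Ar-1-(benzyloxy)-2-phenylethyl]-2H-pyran-2,5(6H)-dione
Conditions: Dess–Martin periodinane, CH2Cl2, 0 °C; crude used at once
Reagents that add atoms: none
Why: Oxidation of the lactol to the lactone with a hypervalent iodine reagent under non-basic conditions that spare the acetals. Dione 18 can enolise to a 5-hydroxy-2-pyranone, which would erase C6, so it is not purified.

Step 12
Reactants: 18 (6S)-6-[(1R,2S)-2-Ar-1-(benzyloxy)-2-phenylethyl]-2H-pyran-2,5(6H)-dione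
Product: 19 (5S,6R)-6-[(1R,2S)-2-Ar-1-(benzyloxy)-2-phenylethyl]-5-hydroxy-5,6-dihydro-2H-pyran-2-one
Conditions: NaBH4, CeCl3·7H2O, MeOH/CH2Cl2, −78 °C
Reagents that add atoms: none
Why: Luche 1,2-reduction; the ring of 18 is nearly flat, so hydride should add to the C5 ketone from the face opposite the large C6 substituent and leave the hydroxyl cis to it (5S). The lactone carbonyl and the conjugated alkene are not reduced at this temperature.

Step 13
Reactants: 19 (5S,6R)-6-[(1R,2S)-2-Ar-1-(benzyloxy)-2-phenylethyl]-5-hydroxy-5,6-dihydro-2H-pyran-2-one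
Product: 20 (5S,6S)-6-[(1R,2S)-2-Ar-1-(benzyloxy)-2-phenylethyl]-5-(methoxymethoxy)-5,6-dihydro-2H-pyran-2-one
Conditions: MOMCl, i-Pr2NEt, CH2Cl2, 0 °C → rt
Reagents that add atoms: chloromethyl methyl ether, COCCl
Why: Acetal protection of the allylic alcohol with a hindered amine base, mild enough for the unsaturated lactone. It keeps the C5 hydroxyl from being acylated in step 16 and is removed in the last step with the other acetals.

Step 14
Reactants: 20 (5S,6S)-6-[(1R,2S)-2-Ar-1-(benzyloxy)-2-phenylethyl]-5-(methoxymethoxy)-5,6-dihydro-2H-pyran-2-one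
Product: 22 (5S,6S)-6-[(1R,2S)-1-(benzyloxy)-2-{2,6-bis(methoxymethoxy)-4-[(1S)-3-oxo-1-phenylpropoxy]phenyl}-2-phenylethyl]-5-(methoxymethoxy)-5,6-dihydro-2H-pyran-2-one, via diol 21 (not isolated)
Conditions: OsO4 (2 mol %), NaIO4, 2,6-lutidine, dioxane/H2O, rt
Reagents that add atoms: sodium periodate, [Na+].[O-]I(=O)(=O)=O; water, O
Why: Lemieux–Johnson cleavage; OsO4 should dihydroxylate the electron-rich monosubstituted alkene much faster than the electron-poor cis-disubstituted lactone alkene, and periodate cleaves diol 21 as it forms. Ozone is avoided because of ring A.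

Step 15
Reactants: 22 (5S,6S)-6-[(1R,2S)-1-(benzyloxy)-2-{2,6-bis(methoxymethoxy)-4-[(1S)-3-oxo-1-phenylpropoxy]phenyl}-2-phenylethyl]-5-(methoxymethoxy)-5,6-dihydro-2H-pyran-2-one
Product: 23 (3S)-3-{4-[(1S,2R)-2-(benzyloxy)-2-[(2S,3S)-3-(methoxymethoxy)-6-oxo-3,6-dihydro-2H-pyran-2-yl]-1-phenylethyl]-3,5-bis(methoxymethoxy)phenoxy}-3-phenylpropanoic acid
Conditions: NaClO2, NaH2PO4, 2-methylbut-2-ene, t-BuOH/H2O, 0 °C → rt
Reagents that add atoms: sodium chlorite, [Na+].[O-]Cl=O
Why: Pinnick oxidation of the aldehyde under buffered, weakly acidic conditions; the alkene scavenger removes hypochlorous acid, which would otherwise chlorinate ring A.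

Step 16
Reactants: 23 (3S)-3-{4-[(1S,2R)-2-(benzyloxy)-2-[(2S,3S)-3-(methoxymethoxy)-6-oxo-3,6-dihydro-2H-pyran-2-yl]-1-phenylethyl]-3,5-bis(methoxymethoxy)phenoxy}-3-phenylpropanoic acid
Product: 25 (2S)-6-[(1S,2R)-2-(benzyloxy)-2-[(2S,3S)-3-(methoxymethoxy)-6-oxo-3,6-dihydro-2H-pyran-2-yl]-1-phenylethyl]-5,7-bis(methoxymethoxy)-2-phenyl-2,3-dihydro-4H-chromen-4-one, via mixed trifluoroacetic anhydride 24 (not isolated)
Conditions: (CF3CO)2O (1.5 equiv), CH2Cl2, 0 °C
Reagents that add atoms: none
Why: Intramolecular Friedel–Crafts acylation through the mixed anhydride forms C4′–C4a′ and closes ring C. The ether oxygen is already O1′ and the two positions ortho to it are equivalent, so only one regioisomer can form. The phloroglucinol-type ring should react at 0 °C without a Lewis acid, conditions under which the benzylic C2′–O bond and the lactone should survive; partial loss of the acetal next to the new ketone would be of no consequence.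

Step 17
Reactants: 25 (2S)-6-[(1S,2R)-2-(benzyloxy)-2-[(2S,3S)-3-(methoxymethoxy)-6-oxo-3,6-dihydro-2H-pyran-2-yl]-1-phenylethyl]-5,7-bis(methoxymethoxy)-2-phenyl-2,3-dihydro-4H-chromen-4-one
Product: 26 (2S)-5,7-dihydroxy-6-[(1S,2R)-2-hydroxy-2-[(2R,3S)-3-hydroxy-6-oxo-3,6-dihydro-2H-pyran-2-yl]-1-phenylethyl]-2-phenyl-2,3-dihydro-4H-chromen-4-one
Conditions: BCl3, C6HMe5, CH2Cl2, −78 → −30 °C; MeOH quench
Reagents that add atoms: none
Why: Lewis-acid ether cleavage; BCl3 removes the three methoxymethyl acetals and, with pentamethylbenzene as a non-basic scavenger for the benzyl cation, the C7 benzyl ether in the same operation. No base and no hydrogen are used, so the conjugated lactone, the free C7 hydroxyl beside it and the C2′ centre are not put at risk.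

## Compound list

1 | 2,4,6-trihydroxybenzaldehyde | O=Cc1c(O)cc(O)cc1O | starting material
2 | (1R)-1-phenylbut-3-en-1-ol | C=CC[C@@H](O)c1ccccc1 | starting material
3 | 2,6-dihydroxy-4-{[(1S)-1-phenylbut-3-en-1-yl]oxy}benzaldehyde | C=CC[C@@H](c1ccccc1)Oc1cc(O)c(C=O)c(O)c1 | intermediate
4 | 2-hydroxy-6-(methoxymethoxy)-4-{[(1S)-1-phenylbut-3-en-1-yl]oxy}benzaldehyde | C=CC[C@@H](c1ccccc1)Oc1cc(O)c(C=O)c(OCOC)c1 | intermediate
5 | phenylmagnesium bromide | Br[Mg]c1ccccc1 | starting material
6 | 2-[hydroxy(phenyl)methyl]-3-(methoxymethoxy)-5-{[(1S)-1-phenylbut-3-en-1-yl]oxy}phenol (both carbinol epimers) | C=CC[C@@H](c1ccccc1)Oc1cc(O)c(C(O)c2ccccc2)c(OCOC)c1 | intermediate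
7 | 3-(methoxymethoxy)-2-[(4-methylbenzenesulfonyl)(phenyl)methyl]-5-{[(1S)-1-phenylbut-3-en-1-yl]oxy}phenol (both epimers at the sulfonyl-bearing carbon) | C=CC[C@@H](c1ccccc1)Oc1cc(O)c(C(c2ccccc2)S(=O)(=O)c2ccc(C)cc2)c(OCOC)c1 | intermediate
8 | (benzyloxy)acetyl chloride | O=C(Cl)COCc1ccccc1 | starting material
9 | (6E)-6-benzylidene-5-(methoxymethoxy)-3-{[(1S)-1-phenylbut-3-en-1-yl]oxy}cyclohexa-2,4-dien-1-one | C=CC[C@@H](c1ccccc1)OC1=CC(=O)/C(=C/c2ccccc2)C(OCOC)=C1 | intermediate
10 | (3R,4S)-3-(benzyloxy)-5-(methoxymethoxy)-4-phenyl-7-{[(1S)-1-phenylbut-3-en-1-yl]oxy}-3,4-dihydro-2H-chromen-2-one | O=C1Oc2cc(O[C@@H](CC=C)c3ccccc3)cc(OCOC)c2[C@H](c2ccccc2)[C@H]1OCc1ccccc1 | intermediate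
11 | (2R,3S)-2-(benzyloxy)-3-[2-hydroxy-6-(methoxymethoxy)-4-{[(1S)-1-phenylbut-3-en-1-yl]oxy}phenyl]-N-methoxy-N-methyl-3-phenylpropanamide | CON(C)C(=O)[C@H](OCc1ccccc1)[C@@H](c1ccccc1)c1c(O)cc(O[C@@H](CC=C)c2ccccc2)cc1OCOC | intermediate
12 | (2R,3S)-3-Ar-2-(benzyloxy)-N-methoxy-N-methyl-3-phenylpropanamide | CON(C)C(=O)[C@H](OCc1ccccc1)[C@@H](c1ccccc1)c1c(OCOC)cc(O[C@@H](CC=C)c2ccccc2)cc1OCOC | intermediate
13 | furan | c1ccoc1 | starting material
14 | 2-furyllithium | [Li]c1ccco1 | intermediate
15 | (2R,3S)-3-Ar-2-(benzyloxy)-1-(furan-2-yl)-3-phenylpropan-1-one | O=C(c1ccco1)[C@H](OCc1ccccc1)[C@@H](c1ccccc1)c1c(OCOC)cc(O[C@@H](CC=C)c2ccccc2)cc1OCOC | intermediate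
16 | (1S,2R,3S)-3-Ar-2-(benzyloxy)-1-(furan-2-yl)-3-phenylpropan-1-ol | O[C@H](c1ccco1)[C@H](OCc1ccccc1)[C@@H](c1ccccc1)c1c(OCOC)cc(O[C@@H](CC=C)c2ccccc2)cc1OCOC | intermediate
17 | (2S)-2-[(1R,2S)-2-Ar-1-(benzyloxy)-2-phenylethyl]-6-hydroxy-2H-pyran-3(6H)-one (both C6 epimers) | OC1C=CC(=O)[C@H]([C@H](OCc2ccccc2)[C@@H](c2ccccc2)c2c(OCOC)cc(O[C@@H](CC=C)c3ccccc3)cc2OCOC)O1 | intermediate
18 | (6S)-6-[(1R,2S)-2-Ar-1-(benzyloxy)-2-phenylethyl]-2H-pyran-2,5(6H)-dione | O=C1C=CC(=O)[C@H]([C@H](OCc2ccccc2)[C@@H](c2ccccc2)c2c(OCOC)cc(O[C@@H](CC=C)c3ccccc3)cc2OCOC)O1 | intermediate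
19 | (5S,6R)-6-[(1R,2S)-2-Ar-1-(benzyloxy)-2-phenylethyl]-5-hydroxy-5,6-dihydro-2H-pyran-2-one | O=C1C=C[C@H](O)[C@H]([C@H](OCc2ccccc2)[C@@H](c2ccccc2)c2c(OCOC)cc(O[C@@H](CC=C)c3ccccc3)cc2OCOC)O1 | intermediate
20 | (5S,6S)-6-[(1R,2S)-2-Ar-1-(benzyloxy)-2-phenylethyl]-5-(methoxymethoxy)-5,6-dihydro-2H-pyran-2-one | O=C1C=C[C@H](OCOC)[C@H]([C@H](OCc2ccccc2)[C@@H](c2ccccc2)c2c(OCOC)cc(O[C@@H](CC=C)c3ccccc3)cc2OCOC)O1 | intermediate
21 | (5S,6S)-6-[(1R,2S)-1-(benzyloxy)-2-{4-[(1S)-3,4-dihydroxy-1-phenylbutoxy]-2,6-bis(methoxymethoxy)phenyl}-2-phenylethyl]-5-(methoxymethoxy)-5,6-dihydro-2H-pyran-2-one (both epimers at the new carbinol carbon) | O=C1C=C[C@H](OCOC)[C@H]([C@H](OCc2ccccc2)[C@@H](c2ccccc2)c2c(OCOC)cc(O[C@@H](CC(O)CO)c3ccccc3)cc2OCOC)O1 | intermediate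
22 | (5S,6S)-6-[(1R,2S)-1-(benzyloxy)-2-{2,6-bis(methoxymethoxy)-4-[(1S)-3-oxo-1-phenylpropoxy]phenyl}-2-phenylethyl]-5-(methoxymethoxy)-5,6-dihydro-2H-pyran-2-one | O=C1C=C[C@H](OCOC)[C@H]([C@H](OCc2ccccc2)[C@@H](c2ccccc2)c2c(OCOC)cc(O[C@@H](CC=O)c3ccccc3)cc2OCOC)O1 | intermediate
23 | (3S)-3-{4-[(1S,2R)-2-(benzyloxy)-2-[(2S,3S)-3-(methoxymethoxy)-6-oxo-3,6-dihydro-2H-pyran-2-yl]-1-phenylethyl]-3,5-bis(methoxymethoxy)phenoxy}-3-phenylpropanoic acid | O=C1C=C[C@H](OCOC)[C@H]([C@H](OCc2ccccc2)[C@@H](c2ccccc2)c2c(OCOC)cc(O[C@@H](CC(=O)O)c3ccccc3)cc2OCOC)O1 | intermediate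
24 | mixed anhydride of 23 with trifluoroacetic acid | O=C1C=C[C@H](OCOC)[C@H]([C@H](OCc2ccccc2)[C@@H](c2ccccc2)c2c(OCOC)cc(O[C@@H](CC(=O)OC(=O)C(F)(F)F)c3ccccc3)cc2OCOC)O1 | intermediate
25 | (2S)-6-[(1S,2R)-2-(benzyloxy)-2-[(2S,3S)-3-(methoxymethoxy)-6-oxo-3,6-dihydro-2H-pyran-2-yl]-1-phenylethyl]-5,7-bis(methoxymethoxy)-2-phenyl-2,3-dihydro-4H-chromen-4-one | O=C1C=C[C@H](OCOC)[C@H]([C@H](OCc2ccccc2)[C@@H](c2ccccc2)c2c(OCOC)cc3c(c2OCOC)C(=O)C[C@@H](c2ccccc2)O3)O1 | intermediate
26 | (2S)-5,7-dihydroxy-6-[(1S,2R)-2-hydroxy-2-[(2R,3S)-3-hydroxy-6-oxo-3,6-dihydro-2H-pyran-2-yl]-1-phenylethyl]-2-phenyl-2,3-dihydro-4H-chromen-4-one | O=C1C=C[C@H](O)[C@H]([C@H](O)[C@@H](c2ccccc2)c2c(O)cc3c(c2O)C(=O)C[C@@H](c2ccccc2)O3)O1 | target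

## Step count and least certain steps

Total step count: 17. Longest linear sequence: 17 steps (1 to 26); 2, 5, 8 and 13 are bought.

Step 5 (key step). The most likely failure is a slow Michael addition of the catalyst-bound enolate to 9, whose two alkoxy donors lower its electrophilicity and whose peri substituent crowds the exocyclic carbon. Ketene dimerisation or uncatalysed, non-selective cycloaddition of free benzyloxyketene could then take over. Reaction of 9 through both alkene geometries would erode face selectivity at C8. The fallback keeps the same bonds but changes the activation mode to enamine catalysis. It sets out from 7. Quinone methide 9 is generated as before and treated with (benzyloxy)acetaldehyde F1 and a diarylprolinol silyl ether catalyst. Michael addition of the enamine and hemiacetalisation give the trans chroman-2-ol F2 (C2 epimers), and oxidation of the lactol (TEMPO, PhI(OAc)2) returns to the route at 10.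

Step 1. Etherification may occur at an ortho hydroxyl or twice, because the second ortho hydroxyl is not hydrogen bonded at any given moment. The benzylic oxyphosphonium ion may also ionise, with partial loss of configuration. The fallback sets out from 2 and removes the regiochemical question by using a symmetrical phenol. Mitsunobu reaction of 2 with excess phloroglucinol F3 gives the mono-ether F4, and both remaining hydroxyls are protected to give the bis-acetal F5. Lithiation with n-BuLi between the two acetal oxygens gives the aryllithium F6, which is formylated with DMF to the aldehyde F7. MgBr2·OEt2 then removes one of the two acetals flanking the formyl group; the chelated magnesium phenoxide resists a second cleavage. The route is rejoined at 4.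

Step 9. Turnover may be slow, or face selectivity poor, because the ketone sits next to a very bulky α-carbon; prolonged exposure to the amine could epimerise C7. The fallback sets out from 12 and makes C6 by addition instead of reduction. i-Bu2AlH reduces the Weinreb amide to the aldehyde F8. 2-Furylmagnesium bromide F9 (from 14 and MgBr2·OEt2) adds under chelation control, with magnesium bridging the aldehyde and benzyloxy oxygens and attack past the small hydrogen. This should give the same 6,7-syn carbinol, returning at 16.

Step 14. The lactone alkene may be dihydroxylated competitively, or the terminal alkene may turn over slowly. The fallback sets out from 20 and uses an electrophilic oxidant to which the electron-poor alkene is inert. Dimethyldioxirane in acetone at 0 °C gives the terminal epoxide F10, and H5IO6 in wet THF opens and cleaves it to return at 22.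

Step 16. Three processes compete with the ring closure:
- C-trifluoroacetylation of the very electron-rich ring A by excess anhydride;
- ionisation of the benzylic C2′–O bond by the liberated acid, with loss of configuration or fragmentation;
- acid cleavage of acetals.

The fallback sets out from 22 and forms C4′–C4a′ under neutral conditions at the alcohol oxidation level. N-Iodosuccinimide iodinates ring A ortho to the ether oxygen to give the aryl iodide F11. A Nozaki–Hiyama–Kishi cyclisation (CrCl2, NiCl2 cat., DMF) gives the flavan-4-ol F12, and Dess–Martin periodinane oxidises it to return at 25.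

Step 17. Four things may go wrong:
- incomplete cleavage of the hindered secondary benzyl ether at the temperature the lactone tolerates;
- alkylation of C8′ by the benzyl cation;
- Lewis-acid opening of ring C at the benzylic C2′–O bond;
- isomerisation of the hydroxy lactone to a butenolide during the quench.

The fallback sets out from 25 and separates the two deprotections. DDQ under visible-light irradiation in wet CH2Cl2 removes the benzyl group oxidatively to give the C7 alcohol F13. Me2BBr at −78 °C followed by aqueous NaHCO3 then removes the three acetals and returns at 26.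

## Further compounds

F1 | step 5 | (benzyloxy)acetaldehyde | O=CCOCc1ccccc1
F2 | step 5 | (3R,4S)-3-(benzyloxy)-5-(methoxymethoxy)-4-phenyl-7-{[(1S)-1-phenylbut-3-en-1-yl]oxy}-3,4-dihydro-2H-chromen-2-ol (both C2 epimers) | OC1Oc2cc(O[C@@H](CC=C)c3ccccc3)cc(OCOC)c2[C@H](c2ccccc2)[C@H]1OCc1ccccc1
F3 | step 1 | phloroglucinol (benzene-1,3,5-triol) | Oc1cc(O)cc(O)c1
F4 | step 1 | 5-{[(1S)-1-phenylbut-3-en-1-yl]oxy}benzene-1,3-diol | C=CC[C@@H](c1ccccc1)Oc1cc(O)cc(O)c1
F5 | step 1 | 1,3-bis(methoxymethoxy)-5-{[(1S)-1-phenylbut-3-en-1-yl]oxy}benzene | C=CC[C@@H](c1ccccc1)Oc1cc(OCOC)cc(OCOC)c1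
F6 | step 1 | 2,6-bis(methoxymethoxy)-4-{[(1S)-1-phenylbut-3-en-1-yl]oxy}phenyllithium | [Li]c1c(OCOC)cc(O[C@@H](CC=C)c2ccccc2)cc1OCOC
F7 | step 1 | 2,6-bis(methoxymethoxy)-4-{[(1S)-1-phenylbut-3-en-1-yl]oxy}benzaldehyde | C=CC[C@@H](c1ccccc1)Oc1cc(OCOC)c(C=O)c(OCOC)c1
F8 | step 9 | (2R,3S)-3-Ar-2-(benzyloxy)-3-phenylpropanal | O=C[C@H](OCc1ccccc1)[C@@H](c1ccccc1)c1c(OCOC)cc(O[C@@H](CC=C)c2ccccc2)cc1OCOC
F9 | step 9 | 2-furylmagnesium bromide | Br[Mg]c1ccco1
F10 | step 14 | (5S,6S)-6-[(1R,2S)-1-(benzyloxy)-2-{2,6-bis(methoxymethoxy)-4-[(1S)-2-(oxiran-2-yl)-1-phenylethoxy]phenyl}-2-phenylethyl]-5-(methoxymethoxy)-5,6-dihydro-2H-pyran-2-one (both epoxide epimers) | O=C1C=C[C@H](OCOC)[C@H]([C@H](OCc2ccccc2)[C@@H](c2ccccc2)c2c(OCOC)cc(O[C@@H](CC4CO4)c3ccccc3)cc2OCOC)O1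
F11 | step 16 | (5S,6S)-6-[(1R,2S)-1-(benzyloxy)-2-{3-iodo-2,6-bis(methoxymethoxy)-4-[(1S)-3-oxo-1-phenylpropoxy]phenyl}-2-phenylethyl]-5-(methoxymethoxy)-5,6-dihydro-2H-pyran-2-one | O=C1C=C[C@H](OCOC)[C@H]([C@H](OCc2ccccc2)[C@@H](c2ccccc2)c2c(OCOC)cc(O[C@@H](CC=O)c3ccccc3)c(I)c2OCOC)O1
F12 | step 16 | (2S)-6-[(1S,2R)-2-(benzyloxy)-2-[(2S,3S)-3-(methoxymethoxy)-6-oxo-3,6-dihydro-2H-pyran-2-yl]-1-phenylethyl]-5,7-bis(methoxymethoxy)-2-phenyl-3,4-dihydro-2H-chromen-4-ol (both C4 epimers) | O=C1C=C[C@H](OCOC)[C@H]([C@H](OCc2ccccc2)[C@@H](c2ccccc2)c2c(OCOC)cc3c(c2OCOC)C(O)C[C@@H](c2ccccc2)O3)O1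
F13 | step 17 | (2S)-6-[(1S,2R)-2-hydroxy-2-[(2S,3S)-3-(methoxymethoxy)-6-oxo-3,6-dihydro-2H-pyran-2-yl]-1-phenylethyl]-5,7-bis(methoxymethoxy)-2-phenyl-2,3-dihydro-4H-chromen-4-one | O=C1C=C[C@H](OCOC)[C@H]([C@H](O)[C@@H](c2ccccc2)c2c(OCOC)cc3c(c2OCOC)C(=O)C[C@@H](c2ccccc2)O3)O1
A1 | alternative 1 | (3S)-3-aryloxy-3-phenylpropanoic acid carrying the bis(tert-butyldimethylsilyl) hydroxy lactone side chain and two methoxymethyl ethers, stereocentres as in the target | O=C1C=C[C@H](O[Si](C)(C)C(C)(C)C)[C@H]([C@H](O[Si](C)(C)C(C)(C)C)[C@@H](c2ccccc2)c2c(OCOC)cc(O[C@@H](CC(=O)O)c3ccccc3)cc2OCOC)O1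
A2 | alternative 1 | fully protected target (tert-butyldimethylsilyl on the C5 and C7 oxygens, methoxymethyl on the C5′ and C7′ oxygens) | O=C1C=C[C@H](O[Si](C)(C)C(C)(C)C)[C@H]([C@H](O[Si](C)(C)C(C)(C)C)[C@@H](c2ccccc2)c2c(OCOC)cc3c(c2OCOC)C(=O)C[C@@H](c2ccccc2)O3)O1
A3 | alternative 2 | 6-substituted 3,6-dihydro-2H-pyran-2-one with free C7 hydroxyl on the bis(methoxymethyl) flavanone | O=C1CC=C[C@H]([C@H](O)[C@@H](c3ccccc3)c3c(OCOC)cc4c(c3OCOC)C(=O)C[C@@H](c3ccccc3)O4)O1
A4 | alternative 2 | 4,5-epoxy lactone, epoxide cis to the C6 side chain | O=C1C[C@@H]2O[C@@H]2[C@H]([C@H](O)[C@@H](c3ccccc3)c3c(OCOC)cc4c(c3OCOC)C(=O)C[C@@H](c3ccccc3)O4)O1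
A5 | alternative 2 | 5-hydroxy-5,6-dihydro-2H-pyran-2-one with free C5 and C7 hydroxyls on the bis(methoxymethyl) flavanone | O=C1C=C[C@H](O)[C@H]([C@H](O)[C@@H](c2ccccc2)c2c(OCOC)cc3c(c2OCOC)C(=O)C[C@@H](c2ccccc2)O3)O1
A6 | alternative 3 | 2-methoxy-3-(methoxymethoxy)-7-[(3E)-2-oxo-4-phenylbut-3-en-1-yl]-4-phenyl-3,4-dihydro-2H,5H-pyrano[4,3-b]pyran-5-one | O=C(/C=C/c1ccccc1)CC1=CC2=C(C(=O)O1)[C@H](c1ccccc1)[C@@H](OCOC)[C@H](OC)O2
A7 | alternative 3 | triacetic acid lactone (4-hydroxy-6-methyl-2H-pyran-2-one) | CC1=CC(O)=CC(=O)O1
A8 | alternative 3 | (2E)-1-[5,7-dihydroxy-2-methoxy-3-(methoxymethoxy)-4-phenyl-3,4-dihydro-2H-chromen-6-yl]-3-phenylprop-2-en-1-one | O=C(/C=C/c1ccccc1)c1c(O)cc2c(c1O)[C@H](c1ccccc1)[C@@H](OCOC)[C@H](OC)O2
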